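**Strategy**

- Retrosynthetic cuts, in order: O1–C2 of both pyranone rings (two 1-(2-hydroxyaryl)-1,3-diketones), C2–C3 of flavone 1 (ketone enolate plus a lactone carbonyl), C2–C3 of flavone 2 (methyl ketone plus an aroyl chloride), the biaryl bond C2′–C8, and last an ester C–O bond.
- Enabling feature: the biaryl bond joins C2′ of ring B to C8 of flavone 2. Its ortho neighbours are C1′, which carries C2 of flavone 1 (a carbon at the acid oxidation level), and C8a, which carries O1 of flavone 2. A C(=O)–O link between these two atoms makes the biaryl coupling intramolecular, fixes the 2′,8 connectivity, and both bridge atoms stay in the target as ring atoms.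
- Forward order: aryl ester, then the six-membered lactone closed through the biaryl bond (Pd-catalysed C–H arylation), then the diketone of flavone 2 built on the acetyl group, then lactone opening by the enolate that brings ring A of flavone 1, then both pyranones closed in one acid step, then debenzylation.
- Stereochemistry: the target has no stereocentre and its biaryl axis is not defined, so no step needs stereocontrol.

Key step: step 4

Remark: the SMILES fixes no configuration at the C2′–C8 axis, so the axis is left uncontrolled; all 1,3-diketones are drawn as diketo tautomers although they should exist largely as enols.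

**Route**

Step 1
Reactants: 1 2,4,6-trihydroxyacetophenone
Product: 2 1-[2,4-bis(benzyloxy)-6-hydroxyphenyl]ethanone
Conditions: BnBr (2.1 equiv), K2CO3 (2.2 equiv), DMF, rt
Reagents that add atoms: benzyl bromide, BrCc1ccccc1
Why: Williamson ether synthesis, expected to stop at the dibenzyl ether because the remaining hydroxyl is hydrogen-bonded to the acetyl carbonyl and is the least acidic and least nucleophilic of the three.

Step 2
Reactants: 3 2-bromo-4-methoxybenzoic acid
Product: 4 2-bromo-4-methoxybenzoyl chloride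
Conditions: (COCl)2, DMF (cat.), CH2Cl2, 0 °C to rt; evaporate, use crude
Reagents that add atoms: oxalyl chloride, O=C(Cl)C(=O)Cl
Why: Acid chloride formation through the Vilsmeier-type chloroiminium species from oxalyl chloride and catalytic DMF, under cold neutral conditions that leave the aryl bromide and the methyl ether untouched.

Step 3
Reactants: 4 2-bromo-4-methoxybenzoyl chloride; 2 1-[2,4-bis(benzyloxy)-6-hydroxyphenyl]ethanone
Product: 5 2-acetyl-3,5-bis(benzyloxy)phenyl 2-bromo-4-methoxybenzoate
Conditions: Et3N, DMAP (cat.), CH2Cl2, 0 °C to rt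
Reagents that add atoms: none
Why: DMAP-catalysed O-acylation of the chelated phenol by the acid chloride, with a tertiary amine that is too weak a base to enolise the acetyl group, so the aroyl group should stay on oxygen.

Step 4
Reactants: 5 2-acetyl-3,5-bis(benzyloxy)phenyl 2-bromo-4-methoxybenzoate
Product: 6 4-acetyl-1,3-bis(benzyloxy)-9-methoxy-6H-benzo[c]chromen-6-one
Conditions: Pd(OAc)2 (10 mol %), PPh3 (20 mol %), NaOAc (2 equiv), DMA, 125 °C, Ar
Reagents that add atoms: none
Why: The cycle should begin with oxidative addition of the aryl bromide to zerovalent palladium (formed in situ from Pd(OAc)2 and PPh3); the ester tether then places the divalent arylpalladium centre over C6 of the phenyl ester ring, the one unsubstituted carbon beside the acyloxy group, where an acetate ligand removes the proton as the Pd–C bond forms (concerted metalation–deprotonation). The resulting diarylpalladium species is a seven-membered oxapalladacycle, and C–C reductive elimination from it contracts to the six-membered lactone ring of the benzo[c]chromen-6-one and returns zerovalent palladium, so the lactone ring closes through the biaryl bond (C10a–C10b) and not through the ester bond, which is already in place. The closest known reaction type is the intramolecular direct arylation of aryl 2-halobenzoates used in the lactone approach to hindered biaryls. No stereocentre arises, and the bridged biaryl axis is configurationally labile, which is of no concern because the target defines no axis. The step needs site selectivity for C8 over C6 of the later flavone 2, and the substrate secures it: the second position ortho to the acyloxy group carries the acetyl group, so only one cyclisation mode exists, and the trioxygenated ring is electron-rich enough for easy metalation. It also needs the aroyl group to stay on oxygen: sodium acetate is too weak a base to enolise the acetyl group at a useful rate, so a Baker–Venkataraman migration should not compete, and after ring closure the lactone carbonyl is held away from the acetyl group, which rules this migration out in all later steps.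

Step 5
Reactants: 6 4-acetyl-1,3-bis(benzyloxy)-9-methoxy-6H-benzo[c]chromen-6-one; 7 4-(benzyloxy)benzoyl chloride
Product: 8 1-[1,3-bis(benzyloxy)-9-methoxy-6-oxo-6H-benzo[c]chromen-4-yl]-3-[4-(benzyloxy)phenyl]propane-1,3-dione
Conditions: 7 (1.1 equiv), MgBr2·OEt2 (2.5 equiv), iPr2NEt (3 equiv), CH2Cl2, rt; 1 M HCl work-up
Reagents that add atoms: none
Why: Crossed Claisen-type C-acylation by soft enolisation, in which the magnesium enolate of the methyl ketone is acylated on carbon by the acid chloride while the far less electrophilic lactone is left alone.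

Step 6
Reactants: 9 2,6-dihydroxy-4-methoxyacetophenone
Product: 10 1-[2-(benzyloxy)-6-hydroxy-4-methoxyphenyl]ethanone
Conditions: BnBr (1.05 equiv), K2CO3 (1.1 equiv), acetone, reflux
Reagents that add atoms: benzyl bromide, BrCc1ccccc1
Why: Williamson monoalkylation of the symmetrical diol, which should stop after one benzyl group because the second hydroxyl then remains chelated to the carbonyl and reacts much more slowly.

Step 7
Reactants: 8 1-[1,3-bis(benzyloxy)-9-methoxy-6-oxo-6H-benzo[c]chromen-4-yl]-3-[4-(benzyloxy)phenyl]propane-1,3-dione; 10 1-[2-(benzyloxy)-6-hydroxy-4-methoxyphenyl]ethanone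
Product: 12 1-[2-(benzyloxy)-6-hydroxy-4-methoxyphenyl]-3-{2-[4,6-bis(benzyloxy)-3-{3-[4-(benzyloxy)phenyl]-3-oxopropanoyl}-2-hydroxyphenyl]-4-methoxyphenyl}propane-1,3-dione, via dilithium phenoxide enolate 11 (not isolated)
Conditions: 10 (3.0 equiv), LiN(SiMe3)2 (6.2 equiv), THF, −78 °C; then 8, −78 to 0 °C; 1 M HCl quench at 0 °C
Reagents that add atoms: lithium bis(trimethylsilyl)amide, [Li+].C[Si](C)(C)[N-][Si](C)(C)C (supplies the lithium of the unisolated intermediate 11; no atom of it remains in 12)
Why: Crossed Claisen condensation in which the enolate carbon of the dianion attacks the activated aryl-ester carbonyl of the lactone and the tetrahedral intermediate expels the phenoxide of ring A of flavone 2, with the excess dianion first masking the diketone of 8 as its enolate and the new diketone pulling the equilibrium forward by its own deprotonation.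

Step 8
Reactants: 12 the open bis(1,3-diketone) of step 7
Product: 13 5,7-bis(benzyloxy)-8-{2-[5-(benzyloxy)-7-methoxy-4-oxo-4H-chromen-2-yl]-5-methoxyphenyl}-2-[4-(benzyloxy)phenyl]-4H-chromen-4-one
Conditions: TsOH·H2O (0.2 equiv), toluene, 90 °C
Reagents that add atoms: none
Why: Twofold acid-catalysed cyclodehydration of 1-(2-hydroxyaryl)-1,3-diketones (the closing stage of the Baker–Venkataraman flavone synthesis), in which each free phenol adds to the distal carbonyl of its own diketone and loss of water gives an aromatic 4-pyranone irreversibly, whereas addition of the phenol of ring A of flavone 2 to the ring B carbonyl gives only a reversible hemiketal.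

Step 9
Reactants: 13 the tetra-O-benzyl biflavone of step 8
Product: 14 5,7-dihydroxy-8-[2-(5-hydroxy-7-methoxy-4-oxo-4H-chromen-2-yl)-5-methoxyphenyl]-2-(4-hydroxyphenyl)-4H-chromen-4-one (CNP0329977.0)
Conditions: H2 (1 atm), 10% Pd/C, THF–MeOH, rt
Reagents that add atoms: none
Why: Catalytic hydrogenolysis of the four benzyl ethers, which does not cleave aryl methyl ethers and is expected to leave the conjugated pyranone double bonds intact at atmospheric pressure.

**Compound list**

1 | 2,4,6-trihydroxyacetophenone | CC(=O)c1c(O)cc(O)cc1O | starting material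
2 | 1-[2,4-bis(benzyloxy)-6-hydroxyphenyl]ethanone | CC(=O)c1c(O)cc(OCc2ccccc2)cc1OCc1ccccc1 | intermediate
3 | 2-bromo-4-methoxybenzoic acid | COc1ccc(C(=O)O)c(Br)c1 | starting material
4 | 2-bromo-4-methoxybenzoyl chloride | COc1ccc(C(=O)Cl)c(Br)c1 | intermediate
5 | 2-acetyl-3,5-bis(benzyloxy)phenyl 2-bromo-4-methoxybenzoate | CC(=O)c1c(OCc2ccccc2)cc(OCc2ccccc2)cc1OC(=O)c1ccc(OC)cc1Br | intermediate
6 | 4-acetyl-1,3-bis(benzyloxy)-9-methoxy-6H-benzo[c]chromen-6-one | CC(=O)c1c(OCc2ccccc2)cc(OCc2ccccc2)c2c1OC(=O)c1ccc(OC)cc1-2 | intermediate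
7 | 4-(benzyloxy)benzoyl chloride | O=C(Cl)c1ccc(OCc2ccccc2)cc1 | starting material
8 | 1-[1,3-bis(benzyloxy)-9-methoxy-6-oxo-6H-benzo[c]chromen-4-yl]-3-[4-(benzyloxy)phenyl]propane-1,3-dione | O=C(CC(=O)c1c(OCc2ccccc2)cc(OCc2ccccc2)c2c1OC(=O)c1ccc(OC)cc1-2)c1ccc(OCc2ccccc2)cc1 | intermediate
9 | 2,6-dihydroxy-4-methoxyacetophenone | CC(=O)c1c(O)cc(OC)cc1O | starting material
10 | 1-[2-(benzyloxy)-6-hydroxy-4-methoxyphenyl]ethanone | CC(=O)c1c(O)cc(OC)cc1OCc1ccccc1 | intermediate
11 | dilithium phenoxide enolate of 10 (not isolated) | [Li+].[Li+].C=C([O-])c1c([O-])cc(OC)cc1OCc1ccccc1 | intermediate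
12 | 1-[2-(benzyloxy)-6-hydroxy-4-methoxyphenyl]-3-{2-[4,6-bis(benzyloxy)-3-{3-[4-(benzyloxy)phenyl]-3-oxopropanoyl}-2-hydroxyphenyl]-4-methoxyphenyl}propane-1,3-dione | COc1cc(O)c(C(=O)CC(=O)c2ccc(OC)cc2-c2c(OCc3ccccc3)cc(OCc3ccccc3)c(C(=O)CC(=O)c3ccc(OCc4ccccc4)cc3)c2O)c(OCc2ccccc2)c1 | intermediate
13 | 5,7-bis(benzyloxy)-8-{2-[5-(benzyloxy)-7-methoxy-4-oxo-4H-chromen-2-yl]-5-methoxyphenyl}-2-[4-(benzyloxy)phenyl]-4H-chromen-4-one | COc1ccc(-c2cc(=O)c3c(OCc4ccccc4)cc(OC)cc3o2)c(-c2c(OCc3ccccc3)cc(OCc3ccccc3)c3c(=O)cc(-c4ccc(OCc5ccccc5)cc4)oc23)c1 | intermediate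
14 | 5,7-dihydroxy-8-[2-(5-hydroxy-7-methoxy-4-oxo-4H-chromen-2-yl)-5-methoxyphenyl]-2-(4-hydroxyphenyl)-4H-chromen-4-one | COc1ccc(-c2cc(=O)c3c(O)cc(OC)cc3o2)c(-c2c(O)cc(O)c3c(=O)cc(-c4ccc(O)cc4)oc23)c1 | target

**Step count**

Total: 9 steps. Longest linear sequence: 7 steps (1 or 3 to 14 through steps 1 or 2, 3, 4, 5, 7, 8, 9).

**Steps most likely to fail**

Step 4. The aroyl group may migrate from oxygen to the acetyl carbon or the ester may be cleaved at 125 °C before the C–H bond is broken; protodebromination and slow metalation at a C–H flanked by two oxygen substituents are further risks. The fallback sets out from 2 and 3 and comes back at 6; it makes the biaryl bond by an intermolecular Suzuki–Miyaura coupling and closes the lactone ring afterwards by acylation. Ketone 2 would be iodinated ortho to the free hydroxyl (N-iodosuccinimide, TFA cat., MeCN, 0 °C) to give 1-[4,6-bis(benzyloxy)-2-hydroxy-3-iodophenyl]ethanone F1. Acid 3 would be esterified (MeOH, H2SO4 cat., reflux) to methyl 2-bromo-4-methoxybenzoate F2, and Miyaura borylation (B2pin2, KOAc, Pd(dppf)Cl2, dioxane, 90 °C) should give methyl 4-methoxy-2-(4,4,5,5-tetramethyl-1,3,2-dioxaborolan-2-yl)benzoate F3. Coupling of F1 with F3 (Pd(OAc)2, SPhos, K3PO4, toluene–H2O, 90 °C) should give methyl 2-[3-acetyl-4,6-bis(benzyloxy)-2-hydroxyphenyl]-4-methoxybenzoate F4, whose phenol is expected to close onto the neighbouring ester under the basic conditions, or on brief warming with TsOH, to give lactone 6.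

Step 7. The doubly charged enolate may act mainly as a base, aggregate, and add too slowly to the lactone carbonyl, so that conversion stalls. The fallback sets out from 8 and 9 and comes back at 14; it uses a phenoxide-free monoanion and closes the two pyranones one after the other. Diol 9 would be benzylated twice (BnBr 2.3 equiv, K2CO3, DMF, 60 °C) to 1-[2,6-bis(benzyloxy)-4-methoxyphenyl]ethanone F5. Its lithium enolate F6 (LiN(SiMe3)2, THF, −78 °C; 3 equiv, the first masking the diketone of 8) would open lactone 8 to 1-[2,6-bis(benzyloxy)-4-methoxyphenyl]-3-{2-[4,6-bis(benzyloxy)-3-{3-[4-(benzyloxy)phenyl]-3-oxopropanoyl}-2-hydroxyphenyl]-4-methoxyphenyl}propane-1,3-dione F7, in which only the phenol of ring A of flavone 2 is free. TsOH·H2O in toluene would then close flavone 2 alone to give 1-[2,6-bis(benzyloxy)-4-methoxyphenyl]-3-(2-{5,7-bis(benzyloxy)-2-[4-(benzyloxy)phenyl]-4-oxo-4H-chromen-8-yl}-4-methoxyphenyl)propane-1,3-dione F8. Hydrogenolysis (H2, 10% Pd/C, THF–MeOH) would remove all five benzyl ethers to give 1-(2,6-dihydroxy-4-methoxyphenyl)-3-{2-[5,7-dihydroxy-2-(4-hydroxyphenyl)-4-oxo-4H-chromen-8-yl]-4-methoxyphenyl}propane-1,3-dione F9. Its dihydroxyaryl ketone ring is symmetrical, so either hydroxyl closes to the same pyranone, and H2SO4 (cat.) in AcOH at 90 °C should give 14.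

Step 8. The phenol freed from the lactone may add to the ring B carbonyl instead of its own diketone, and the hemiketal may fragment by a retro-Claisen path or stall; acid may also strip the peri benzyl ethers, so a mixture of half-closed and partly debenzylated material is possible. The fallback sets out from 8 and comes back at 13; it closes flavone 2 while the ring B carbonyl is still an amide that the phenol does not attack. Lactone 8 would be opened with the aluminium amide from AlMe3 and N,O-dimethylhydroxylamine hydrochloride (CH2Cl2, 0 °C to rt) to give 2-[4,6-bis(benzyloxy)-3-{3-[4-(benzyloxy)phenyl]-3-oxopropanoyl}-2-hydroxyphenyl]-N,4-dimethoxy-N-methylbenzamide F10. TsOH·H2O in toluene would close flavone 2 to give 2-{5,7-bis(benzyloxy)-2-[4-(benzyloxy)phenyl]-4-oxo-4H-chromen-8-yl}-N,4-dimethoxy-N-methylbenzamide F11. Acylation of dianion 11 by this Weinreb amide (THF, −78 to 0 °C; the chelated tetrahedral intermediate prevents over-addition) should give 1-[2-(benzyloxy)-6-hydroxy-4-methoxyphenyl]-3-(2-{5,7-bis(benzyloxy)-2-[4-(benzyloxy)phenyl]-4-oxo-4H-chromen-8-yl}-4-methoxyphenyl)propane-1,3-dione F12, and a second TsOH cyclodehydration would give 13.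

**Further compounds**

F1 | step 4 | 1-[4,6-bis(benzyloxy)-2-hydroxy-3-iodophenyl]ethanone | CC(=O)c1c(O)c(I)c(OCc2ccccc2)cc1OCc1ccccc1
F2 | step 4 | methyl 2-bromo-4-methoxybenzoate | COC(=O)c1ccc(OC)cc1Br
F3 | step 4 | methyl 4-methoxy-2-(4,4,5,5-tetramethyl-1,3,2-dioxaborolan-2-yl)benzoate | COC(=O)c1ccc(OC)cc1B1OC(C)(C)C(C)(C)O1
F4 | step 4 | methyl 2-[3-acetyl-4,6-bis(benzyloxy)-2-hydroxyphenyl]-4-methoxybenzoate | COC(=O)c1ccc(OC)cc1-c1c(O)c(C(C)=O)c(OCc2ccccc2)cc1OCc1ccccc1
F5 | step 7 | 1-[2,6-bis(benzyloxy)-4-methoxyphenyl]ethanone | CC(=O)c1c(OCc2ccccc2)cc(OC)cc1OCc1ccccc1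
F6 | step 7 | lithium enolate of F5 | [Li+].C=C([O-])c1c(OCc2ccccc2)cc(OC)cc1OCc1ccccc1
F7 | step 7 | 1-[2,6-bis(benzyloxy)-4-methoxyphenyl]-3-{2-[4,6-bis(benzyloxy)-3-{3-[4-(benzyloxy)phenyl]-3-oxopropanoyl}-2-hydroxyphenyl]-4-methoxyphenyl}propane-1,3-dione | COc1cc(OCc2ccccc2)c(C(=O)CC(=O)c2ccc(OC)cc2-c2c(OCc3ccccc3)cc(OCc3ccccc3)c(C(=O)CC(=O)c3ccc(OCc4ccccc4)cc3)c2O)c(OCc2ccccc2)c1
F8 | step 7 | 1-[2,6-bis(benzyloxy)-4-methoxyphenyl]-3-(2-{5,7-bis(benzyloxy)-2-[4-(benzyloxy)phenyl]-4-oxo-4H-chromen-8-yl}-4-methoxyphenyl)propane-1,3-dione | COc1cc(OCc2ccccc2)c(C(=O)CC(=O)c2ccc(OC)cc2-c2c(OCc3ccccc3)cc(OCc3ccccc3)c3c(=O)cc(-c4ccc(OCc5ccccc5)cc4)oc23)c(OCc2ccccc2)c1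
F9 | step 7 | 1-(2,6-dihydroxy-4-methoxyphenyl)-3-{2-[5,7-dihydroxy-2-(4-hydroxyphenyl)-4-oxo-4H-chromen-8-yl]-4-methoxyphenyl}propane-1,3-dione | COc1cc(O)c(C(=O)CC(=O)c2ccc(OC)cc2-c2c(O)cc(O)c3c(=O)cc(-c4ccc(O)cc4)oc23)c(O)c1
F10 | step 8 | 2-[4,6-bis(benzyloxy)-3-{3-[4-(benzyloxy)phenyl]-3-oxopropanoyl}-2-hydroxyphenyl]-N,4-dimethoxy-N-methylbenzamide | CON(C)C(=O)c1ccc(OC)cc1-c1c(O)c(C(=O)CC(=O)c2ccc(OCc3ccccc3)cc2)c(OCc2ccccc2)cc1OCc1ccccc1
F11 | step 8 | 2-{5,7-bis(benzyloxy)-2-[4-(benzyloxy)phenyl]-4-oxo-4H-chromen-8-yl}-N,4-dimethoxy-N-methylbenzamide | CON(C)C(=O)c1ccc(OC)cc1-c1c(OCc2ccccc2)cc(OCc2ccccc2)c2c(=O)cc(-c3ccc(OCc4ccccc4)cc3)oc12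
F12 | step 8 | 1-[2-(benzyloxy)-6-hydroxy-4-methoxyphenyl]-3-(2-{5,7-bis(benzyloxy)-2-[4-(benzyloxy)phenyl]-4-oxo-4H-chromen-8-yl}-4-methoxyphenyl)propane-1,3-dione | COc1cc(O)c(C(=O)CC(=O)c2ccc(OC)cc2-c2c(OCc3ccccc3)cc(OCc3ccccc3)c3c(=O)cc(-c4ccc(OCc5ccccc5)cc4)oc23)c(OCc2ccccc2)c1
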